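## Analysis of the target

The target is a 2-aryl-3-methyl-2,3-dihydrobenzofuran neolignan in which a benzene ring (ring A) is fused to a dihydrofuran ring (ring B), with a 3,4,5-trimethoxyphenyl group (ring C) on C2, a methyl group on C3, a methoxy group on C7 and an (E)-prop-1-enyl group on C5. C2 and C3 are the only stereocentres, both are R, and this places the aryl and methyl groups trans on ring B. C2 is a benzylic ether carbon next to an electron-rich arene, so acid can ionise the O1–C2 bond and scramble the trans relationship, and the propenyl group is a styrene-type olefin that is sensitive to acid, oxidants and double-bond migration. Ring A is a 1,2,3,5-tetrasubstituted benzene with hydrogen on C4 and C6, a pattern that electrophilic substitution on a preformed dihydrobenzofuran does not reach reliably, the more so as ring C is at least as nucleophilic as ring A. The difficulty is therefore to combine absolute control of two adjacent stereocentres with a regiodefined ring A. The strategy rests on the sequence around ring A, which is O1 on C7a, OMe on C7, H on C6, a handle on C5 and H on C4. A pyridazine with the tether oxygen on C3, methoxy on C4, hydrogen on C5 and chlorine on C6 delivers exactly this sequence when a terminal alkyne hanging from that oxygen adds across C3 and C6 and the N=N unit leaves.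

## Retrosynthetic reasoning

**C5–propenyl bond.** The target 14 is cut between C5 and the propenyl group, giving aryl chloride 12 and (E)-prop-1-enylboronic acid 13. The olefin is the group least likely to survive a high-temperature benzannulation unchanged, so it is attached last. The chlorine is also useful one step earlier, where it keeps the diazine electron-poor. The forward reaction has to couple an electron-rich aryl chloride with retention of the E geometry.

**Ring A (C3a–C7a and C4–C5).** Chloride 12 is opened at C3a–C7a and C4–C5. This takes ring A and ring B apart in one operation and leads, through cycloadduct 11, to the pyridazinyl ether 10. Cutting here rather than at O1–C2 or C2–C3 means that no stereocentre is made or disturbed when the rings form, because C2 and C3 lie in the tether. Every substituent of ring A comes with the heterocycle, and its position follows from the connectivity of 10. The forward reaction must add an unactivated alkyne across a 1,2-diazine and release the N=N unit as gas before the benzylic ether decomposes.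

**Heteroaryl C–O bond.** Ether 10 is cut between the carbinol oxygen and pyridazine C3, giving alcohol 5 (as alkoxide 9) and the fluoro diazine 8. The heteroaryl C–O bond is cut, not the carbinol C–O bond, because forming the latter would mean substitution at a benzylic stereocentre. Fluorine is placed on C3 so that leaving-group ability decides the site of substitution. With the same halogen on C3 and C6 the outcome would depend on a small and uncertain preference between two similar positions, one of them crowded by the methoxy group.

**C3–F bond.** Fluoride 8 is traced to the purchasable amine 6 through diazonium ion 7. The amino group marks C3 unambiguously, and the forward step only has to exchange it for fluorine.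

**C1–C2 bond of the alcohol.** Alcohol 5 is cut between its two stereocentres, giving aldehyde 3 and the allenylzinc reagent 4. Reagent 4 comes from mesylate 2 of the enantiopure alcohol 1. This one disconnection creates both stereocentres and installs the alkyne. The central chirality of 1 is passed through the axial chirality of 4 to C2, and the cyclic transition state sets C1 anti to it.

## Alternatives that were turned down

Alternative 1: benzannulation of a preformed ring B with a cyclobutenone.
- Disconnection: C3a–C4 and C7–C7a, so that ring A is grown onto a chiral dihydrofuran.
- Forward key step: PdCl2(PhCN)2 with tri(2-furyl)phosphine would couple the vinylstannane tributyl[(2R,3S)-3-methyl-2-(3,4,5-trimethoxyphenyl)-2,3-dihydrofuran-4-yl]stannane A2 with the chloride 3-[(2S)-2-(tert-butyldimethylsilyloxy)propyl]-4-chlorocyclobut-2-en-1-one A3. Warming would open the resulting 4-alkenylcyclobutenone to a dienylketene, which electrocyclises and tautomerises to the phenol (2R,3R)-5-[(2S)-2-(tert-butyldimethylsilyloxy)propyl]-3-methyl-2-(3,4,5-trimethoxyphenyl)-2,3-dihydrobenzofuran-7-ol A1.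
- For: the phenol of A1 appears exactly at C7, and the temperatures are well below those of a diazine cycloaddition. On thermal mildness this plan is the stronger one.
- Against: A1 is still three operations from the target (O-methylation, desilylation, and dehydration of the side-chain alcohol with control of position and geometry of the olefin). A side-chain stereocentre is carried only to be destroyed. A2 is an acid-labile enol ether with two stereocentres, and A3 is a functionalised cyclobutenone; each needs its own multistep synthesis.
- Comparison: the chosen route obtains all ring A substituents from one purchasable heterocycle and needs a single step after ring formation.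

Alternative 2: (4+1) construction of ring B from an ortho-quinone methide and a sulfur ylide.
- Disconnection: O1–C2 and C2–C3.
- Forward key step: Cs2CO3 would release the quinone methide from the racemic sulfone 4-bromo-2-methoxy-6-[1-(4-methylbenzenesulfonyl)ethyl]phenol A5 and the ylide from the sulfonium salt (2R,5R)-2,5-dimethyl-1-(3,4,5-trimethoxybenzyl)thiolan-1-ium bromide A6. A6 is drawn in one enantiomeric series; which antipode leads to the (2R,3R) product would have to be established. Conjugate addition forms C2–C3, and the phenoxide then displaces the sulfide to form O1–C2, giving (2R,3R)-5-bromo-7-methoxy-3-methyl-2-(3,4,5-trimethoxyphenyl)-2,3-dihydrobenzofuran A4.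
- For: the plan is highly convergent and runs at ambient temperature, A5 can be used as the racemate because its stereocentre is erased in the quinone methide, the trans relationship follows from the ring closure, and the bromide of A4 would couple more readily than the chloride 12. On convergence, mildness and the final coupling it is at least as strong as the chosen route.
- Against: both stereocentres are created in the key step. Their absolute sense depends entirely on a stoichiometric chiral sulfide acting on a semi-stabilised benzylic ylide and a transient, methyl-substituted quinone methide, which can also tautomerise to a vinylphenol or oligomerise. Enantiocontrol is the uncertain point and sits in the ring-forming step.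
- Comparison: the chosen route fixes relative and absolute configuration early by chirality transfer from an enantiopure alcohol, so its key step only has to be chemoselective.

Alternative 3: oxidative closure of O1–C2 through a para-quinone methide.
- Disconnection: O1–C2 alone.
- Forward key step: Ag2O would oxidise the 2,6-dimethoxyphenol unit of the bisphenol 4-[(2S)-2-(5-bromo-2-hydroxy-3-methoxyphenyl)propyl]-2,6-dimethoxyphenol A8 to a para-quinone methide. The ring A phenol adds to it in a five-membered closure, and the C3 methyl group steers the aryl group trans, giving the phenol 4-[(2R,3R)-5-bromo-7-methoxy-3-methyl-2,3-dihydrobenzofuran-2-yl]-2,6-dimethoxyphenol A7.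
- For: the closure is biomimetic and mild, only C3 must be set beforehand, and C2 follows by substrate control. On mildness it is stronger than a thermolysis.
- Against: A7 still carries a free para-hydroxyl on ring C, so a methylation is needed after the closure in addition to the coupling. A8, with its isolated benzylic stereocentre, needs an asymmetric synthesis of several steps. The oxidant must distinguish two phenols, and the quinone methide can be intercepted by moisture or by a second molecule. The trans preference at C2 comes only from a reversible addition.
- Comparison: the chosen route needs no phenol differentiation and makes both stereocentres together in a defined anti relationship.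

Key step: step 5

Remark: the allenylzinc addition is assumed to follow its established course (anti SN2' entry of palladium, transmetalation with retention, cyclic SE2' addition); on that basis the (S) mesylate is the correct antipode for the (1R,2R) alcohol.

## Route

Step 1
Reactants: 1 (S)-but-3-yn-2-ol
Product: 2 (S)-but-3-yn-2-yl methanesulfonate
Conditions: MsCl, Et3N, CH2Cl2, −78 °C
Reagents that add atoms: methanesulfonyl chloride, CS(=O)(=O)Cl
Why: O-Sulfonylation of the alcohol; the carbinol C–O bond is not involved, so the S configuration is kept, and the low temperature prevents displacement of the reactive propargylic mesylate by chloride.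

Step 2
Reactants: 2 (S)-but-3-yn-2-yl methanesulfonate; 3 3,4,5-trimethoxybenzaldehyde
Product: 5 (1R,2R)-2-methyl-1-(3,4,5-trimethoxyphenyl)but-3-yn-1-ol, via allenylzinc reagent 4 (not isolated)
Conditions: Pd(OAc)2 (5 mol %), PPh3 (5 mol %), Et2Zn (3 equiv), THF, −78 to −20 °C; aq NH4Cl
Reagents that add atoms: none
Why: Marshall propargylation. Zerovalent palladium, formed from Pd(OAc)2, PPh3 and Et2Zn, displaces the mesylate in an anti SN2' sense to an allenylpalladium species CH3CH=C=CH–Pd(OMs)(PPh3)n, which transmetalates to the (aR)-allenylzinc 4; 4 adds to the aldehyde through a cyclic SE2' transition state on the face that carries zinc. The axial chirality of 4 sets C2 as R, and the preference of the aryl group to lie away from the allenyl methyl group sets C1 as R, which is the anti diastereomer.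

Step 3
Reactants: 6 6-chloro-4-methoxypyridazin-3-amine
Product: 8 6-chloro-3-fluoro-4-methoxypyridazine, via pyridazine-3-diazonium fluoride 7 (not isolated)
Conditions: NaNO2, HF·pyridine (about 70% HF), −10 °C, then 40 °C
Reagents that add atoms: hydrogen fluoride (as HF·pyridine), F
Why: Balz–Schiemann-type fluorodediazoniation of an amino azine: nitrosation gives diazonium ion 7, which loses N2 on warming and is captured by fluoride. Fluorine can only appear where the amino group stood, so the later ether bond is directed to C3 by the leaving group and not by a choice between two chlorides.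

Step 4
Reactants: 5 (1R,2R)-2-methyl-1-(3,4,5-trimethoxyphenyl)but-3-yn-1-ol; 8 6-chloro-3-fluoro-4-methoxypyridazine
Product: 10 6-chloro-4-methoxy-3-{[(1R,2R)-2-methyl-1-(3,4,5-trimethoxyphenyl)but-3-yn-1-yl]oxy}pyridazine, via sodium alkoxide 9 (not isolated)
Conditions: NaH (1.05 equiv), THF, 0 °C; then 8, 0 °C to rt
Reagents that add atoms: none
Why: SNAr (addition–elimination) of alkoxide 9 on the fluoro diazine; fluoride on C3 is displaced much faster than chloride on C6 because addition is rate-limiting and the C–F carbon is the more electrophilic one, so a single regioisomer is expected. The carbinol C–O bond is not broken, so both stereocentres of 5 are carried over, and one equivalent of NaH at 0 °C forms the alkoxide without isomerising the terminal alkyne.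

Step 5
Reactants: 10 6-chloro-4-methoxy-3-{[(1R,2R)-2-methyl-1-(3,4,5-trimethoxyphenyl)but-3-yn-1-yl]oxy}pyridazine
Product: 12 (2R,3R)-5-chloro-7-methoxy-3-methyl-2-(3,4,5-trimethoxyphenyl)-2,3-dihydrobenzofuran, via diazabicyclooctatriene cycloadduct 11 (not isolated)
Conditions: PhNEt2 (degassed, 0.05 M), sealed tube, 200 °C
Reagents that add atoms: none
Why: Intramolecular inverse-electron-demand Diels–Alder reaction of a 3-(but-3-ynyloxy)pyridazine, whose closest known relative is the thermal conversion of 3-chloro-6-(alkynyloxy)pyridazines into 2,3-dihydrobenzofurans; the C3=C4–C5=C6 unit of the electron-poor diazine is the diene and the tethered alkyne the dienophile. The concerted (4+2) addition joins the internal alkyne carbon to pyridazine C3 (C3a–C7a) and the terminal alkyne carbon to C6 (C4–C5) to give the bridged adduct 11, which expels N2 in a retro-(4+2) step and so aromatises. Ring A is closed by the cycloaddition itself through the two new C–C bonds, and ring B closes in the same event as a fused five-membered ring, exo with respect to the alkyne, because O1, C2 and C3 span the diene terminus and the dienophile. No stereocentre is created: the bridgeheads of 11 become aromatic carbons, and C2 and C3 lie in the tether and are not touched. The regiochemistry cannot vary, since a three-atom tether lets only the internal alkyne carbon reach C3, which puts OMe on C7, Cl on C5 and the former alkyne C–H on C4. What the step needs is chemoselectivity for cycloaddition over thermal loss of the benzylic pyridazinyl ether: the chlorine on C6 keeps the diene electron-poor despite the methoxy group, the two tether substituents favour the folded reactive conformer, and the dilute, acid-free, weakly basic medium suppresses ionisation of the benzylic C–O bond.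

Step 6
Reactants: 12 (2R,3R)-5-chloro-7-methoxy-3-methyl-2-(3,4,5-trimethoxyphenyl)-2,3-dihydrobenzofuran; 13 (E)-prop-1-enylboronic acid
Product: 14 (2R,3R)-7-methoxy-3-methyl-5-[(E)-prop-1-en-1-yl]-2-(3,4,5-trimethoxyphenyl)-2,3-dihydrobenzofuran
Conditions: Pd(OAc)2 (3 mol %), SPhos (2-dicyclohexylphosphino-2',6'-dimethoxybiphenyl, 6 mol %), K3PO4, toluene/H2O, 90 °C
Reagents that add atoms: none
Why: Suzuki–Miyaura coupling; the electron-rich dialkylbiarylphosphine lets zerovalent palladium insert into the aryl C–Cl bond, and transmetalation and reductive elimination keep the E geometry of 13. The weakly basic two-phase medium leaves the benzylic ether and both stereocentres untouched, and the sensitive propenyl group is introduced only after the thermolysis.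

## Compound list

1 | (S)-but-3-yn-2-ol | C#C[C@H](C)O | starting material
2 | (S)-but-3-yn-2-yl methanesulfonate | C#C[C@H](C)OS(C)(=O)=O | intermediate
3 | 3,4,5-trimethoxybenzaldehyde | COc1cc(C=O)cc(OC)c1OC | starting material
4 | [(aR)-buta-1,2-dien-1-yl](ethyl)zinc | [H]C(C)=[C@@]=C([H])[Zn]CC | intermediate (not isolated)
5 | (1R,2R)-2-methyl-1-(3,4,5-trimethoxyphenyl)but-3-yn-1-ol | C#C[C@@H](C)[C@H](c1cc(OC)c(OC)c(OC)c1)O | intermediate
6 | 6-chloro-4-methoxypyridazin-3-amine | COc1cc(Cl)nnc1N | starting material
7 | 6-chloro-4-methoxypyridazine-3-diazonium fluoride | COc1cc(Cl)nnc1[N+]#N.[F-] | intermediate (not isolated)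
8 | 6-chloro-3-fluoro-4-methoxypyridazine | COc1cc(Cl)nnc1F | intermediate
9 | sodium (1R,2R)-2-methyl-1-(3,4,5-trimethoxyphenyl)but-3-yn-1-olate | C#C[C@@H](C)[C@H](c1cc(OC)c(OC)c(OC)c1)[O-].[Na+] | intermediate (not isolated)
10 | 6-chloro-4-methoxy-3-{[(1R,2R)-2-methyl-1-(3,4,5-trimethoxyphenyl)but-3-yn-1-yl]oxy}pyridazine | C#C[C@@H](C)[C@H](c1cc(OC)c(OC)c(OC)c1)Oc1nnc(Cl)cc1OC | intermediate
11 | bridged (4+2) adduct of 10, a 2,3-diazabicyclo[2.2.2]octa-2,5,7-triene fused to ring B with (2R,3R) tether carbons and undefined bridgeheads | ClC12C=C3[C@@H](C)[C@H](c4cc(OC)c(OC)c(OC)c4)OC3(N=N1)C(OC)=C2 | intermediate (not isolated)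
12 | (2R,3R)-5-chloro-7-methoxy-3-methyl-2-(3,4,5-trimethoxyphenyl)-2,3-dihydrobenzofuran | Clc1cc(OC)c2c(c1)[C@@H](C)[C@H](c1cc(OC)c(OC)c(OC)c1)O2 | intermediate
13 | (E)-prop-1-enylboronic acid | C/C=C/B(O)O | starting material
14 | (2R,3R)-7-methoxy-3-methyl-5-[(E)-prop-1-en-1-yl]-2-(3,4,5-trimethoxyphenyl)-2,3-dihydrobenzofuran | C/C=C/c1cc(OC)c2c(c1)[C@@H](C)[C@H](c1cc(OC)c(OC)c(OC)c1)O2 | target

## Step count and least certain steps

Total step count: 6. Longest linear sequence: 5 steps (1 → 2 → 5 → 10 → 12 → 14); the branch 6 → 8 is one step.

**Step 5 (key step).**
- What may go wrong: the cycloaddition may be too slow at temperatures the ether tolerates. The methoxy group on C4 donates into the diazine and raises the energy of the diene acceptor orbital, so prolonged heating may be needed. Under such heating the benzylic pyridazinyl ether can fragment before it cyclises, either by syn-elimination through the ring nitrogen and the propargylic hydrogen or by ionisation of the benzylic C–O bond with migration to nitrogen.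
- Fallback: it sets out from 5 and comes back at 12; it removes the donor from the diene and adds the C7 oxygen afterwards. Alcohol 5 would be deprotonated with NaH and joined to purchased, symmetrical 3,6-dichloropyridazine, where no regiochemical question arises, to give 3-chloro-6-{[(1R,2R)-2-methyl-1-(3,4,5-trimethoxyphenyl)but-3-yn-1-yl]oxy}pyridazine F1. This is the parent substrate type of the benzannulation and a more electron-poor diene, so its thermolysis should proceed at lower temperature to (2R,3R)-5-chloro-3-methyl-2-(3,4,5-trimethoxyphenyl)-2,3-dihydrobenzofuran F2. C–H borylation with B2pin2, [Ir(OMe)(cod)]2 and 4,4'-di-tert-butyl-2,2'-bipyridine is expected at C7, the only ring A C–H position not flanked by chlorine (the ring C positions are flanked on both sides). It would give 2-[(2R,3R)-5-chloro-3-methyl-2-(3,4,5-trimethoxyphenyl)-2,3-dihydrobenzofuran-7-yl]-4,4,5,5-tetramethyl-1,3,2-dioxaborolane F3. Oxidation with NaBO3 in THF/H2O would give (2R,3R)-5-chloro-3-methyl-2-(3,4,5-trimethoxyphenyl)-2,3-dihydrobenzofuran-7-ol F4, and methylation with MeI and K2CO3 would return 12.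

**Step 3.**
- What may go wrong: the very electrophilic diazonium ion may be captured by water instead of fluoride (hydrolysis to the pyridazinone), and the reactive fluoro diazine may be lost by hydrolysis during work-up.
- Fallback: it sets out from 5 and comes back at 10; regiocontrol then rests on substrate bias and separation instead of on the leaving group. Purchased 3,4,6-trichloropyridazine would be treated with one equivalent of NaOMe in MeOH at 0 °C, where the 4-chloride, para to N1 and flanked by the 3-chloride, is displaced first, to give 3,6-dichloro-4-methoxypyridazine F5. Alkoxide 9, made from 5 as in step 4, would then be treated with it in toluene at 0 °C. The methoxy group activates the neighbouring carbon inductively and can hold the sodium ion close to C3, which favours 10. Attack at C6 would give the isomeric ether 3-chloro-4-methoxy-6-{[(1R,2R)-2-methyl-1-(3,4,5-trimethoxyphenyl)but-3-yn-1-yl]oxy}pyridazine F6, which would have to be removed by chromatography before the thermolysis.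

**Step 2.**
- What may go wrong: facial discrimination in the cyclic transition state may be incomplete for a flat aryl aldehyde, and the allenylzinc species may partly racemise ahead of a slow addition to an electron-rich aldehyde; both erode diastereomeric and enantiomeric purity.
- Fallback: it sets out from 3 and comes back at 5; stereocontrol is moved from the reagent to a catalyst. Aldehyde 3 would be treated with an excess of racemic pinacol buta-1,2-dien-1-ylboronate and a catalytic amount of one enantiomer of 3,3'-bis(2,4,6-triisopropylphenyl)-1,1'-binaphthyl-2,2'-diyl hydrogen phosphate in toluene; the catalyst antipode that leads to the (1R,2R) series would be fixed in a test run. This is a chiral Brønsted acid-catalysed allenylboration run under kinetic resolution of the boronate, and it is expected to give the anti alcohol 5 directly. The sequence makes no compound outside the list, which is recorded as F0.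

**Step 6.**
- What may go wrong: oxidative addition into the electron-rich C–Cl bond may be slow, so that protodeboronation or oligomerisation of the alkenylboronic acid and partial loss of olefin geometry compete.
- Fallback: it sets out from 12 and comes back at 14; the olefin is brought in as a robust allyl group and moved into conjugation afterwards. Stille coupling of 12 with allyltributylstannane using Pd[P(t-Bu)3]2 and CsF in dioxane would give (2R,3R)-7-methoxy-3-methyl-5-(prop-2-en-1-yl)-2-(3,4,5-trimethoxyphenyl)-2,3-dihydrobenzofuran F7. Isomerisation with PdCl2(MeCN)2 would then move the double bond into conjugation with ring A and give the thermodynamically favoured E olefin 14.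

## Further compounds

F1 | step 5 | 3-chloro-6-{[(1R,2R)-2-methyl-1-(3,4,5-trimethoxyphenyl)but-3-yn-1-yl]oxy}pyridazine | C#C[C@@H](C)[C@H](c1cc(OC)c(OC)c(OC)c1)Oc1ccc(Cl)nn1
F2 | step 5 | (2R,3R)-5-chloro-3-methyl-2-(3,4,5-trimethoxyphenyl)-2,3-dihydrobenzofuran | Clc1ccc2c(c1)[C@@H](C)[C@H](c1cc(OC)c(OC)c(OC)c1)O2
F3 | step 5 | 2-[(2R,3R)-5-chloro-3-methyl-2-(3,4,5-trimethoxyphenyl)-2,3-dihydrobenzofuran-7-yl]-4,4,5,5-tetramethyl-1,3,2-dioxaborolane | Clc1cc(B3OC(C)(C)C(C)(C)O3)c2c(c1)[C@@H](C)[C@H](c1cc(OC)c(OC)c(OC)c1)O2
F4 | step 5 | (2R,3R)-5-chloro-3-methyl-2-(3,4,5-trimethoxyphenyl)-2,3-dihydrobenzofuran-7-ol | Clc1cc(O)c2c(c1)[C@@H](C)[C@H](c1cc(OC)c(OC)c(OC)c1)O2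
F5 | step 3 | 3,6-dichloro-4-methoxypyridazine | COc1cc(Cl)nnc1Cl
F6 | step 3 | 3-chloro-4-methoxy-6-{[(1R,2R)-2-methyl-1-(3,4,5-trimethoxyphenyl)but-3-yn-1-yl]oxy}pyridazine | C#C[C@@H](C)[C@H](c1cc(OC)c(OC)c(OC)c1)Oc1cc(OC)c(Cl)nn1
F0 | step 2 | none | none
F7 | step 6 | (2R,3R)-7-methoxy-3-methyl-5-(prop-2-en-1-yl)-2-(3,4,5-trimethoxyphenyl)-2,3-dihydrobenzofuran | C=CCc1cc(OC)c2c(c1)[C@@H](C)[C@H](c1cc(OC)c(OC)c(OC)c1)O2
A1 | alternative 1 | (2R,3R)-5-[(2S)-2-(tert-butyldimethylsilyloxy)propyl]-3-methyl-2-(3,4,5-trimethoxyphenyl)-2,3-dihydrobenzofuran-7-ol | CC(C)(C)[Si](C)(C)O[C@@H](C)Cc1cc(O)c2c(c1)[C@@H](C)[C@H](c1cc(OC)c(OC)c(OC)c1)O2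
A2 | alternative 1 | tributyl[(2R,3S)-3-methyl-2-(3,4,5-trimethoxyphenyl)-2,3-dihydrofuran-4-yl]stannane | C1=C([Sn](CCCC)(CCCC)CCCC)[C@@H](C)[C@H](c2cc(OC)c(OC)c(OC)c2)O1
A3 | alternative 1 | 3-[(2S)-2-(tert-butyldimethylsilyloxy)propyl]-4-chlorocyclobut-2-en-1-one | CC(C)(C)[Si](C)(C)O[C@@H](C)CC1=CC(=O)C1Cl
A4 | alternative 2 | (2R,3R)-5-bromo-7-methoxy-3-methyl-2-(3,4,5-trimethoxyphenyl)-2,3-dihydrobenzofuran | Brc1cc(OC)c2c(c1)[C@@H](C)[C@H](c1cc(OC)c(OC)c(OC)c1)O2
A5 | alternative 2 | 4-bromo-2-methoxy-6-[1-(4-methylbenzenesulfonyl)ethyl]phenol | CC(c1cc(Br)cc(OC)c1O)S(=O)(=O)c1ccc(C)cc1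
A6 | alternative 2 | (2R,5R)-2,5-dimethyl-1-(3,4,5-trimethoxybenzyl)thiolan-1-ium bromide | C[C@@H]1CC[C@@H](C)[S+]1Cc1cc(OC)c(OC)c(OC)c1.[Br-]
A7 | alternative 3 | 4-[(2R,3R)-5-bromo-7-methoxy-3-methyl-2,3-dihydrobenzofuran-2-yl]-2,6-dimethoxyphenol | Brc1cc(OC)c2c(c1)[C@@H](C)[C@H](c1cc(OC)c(O)c(OC)c1)O2
A8 | alternative 3 | 4-[(2S)-2-(5-bromo-2-hydroxy-3-methoxyphenyl)propyl]-2,6-dimethoxyphenol | Oc1c(OC)cc(Br)cc1[C@@H](C)Cc1cc(OC)c(O)c(OC)c1
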